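**Assumption:** the SMILES is taken as definitive. It corresponds to 1β,6α-diacetoxy-9α-hydroxy-5α-drim-7-ene-11,12-dial (10β-CH3; 1R,5S,6S,9S,10R in drimane numbering). Drimane numbering and α/β (β = face of the C10 methyl) are used throughout. The route is a design and has not been run; selectivities are argued by analogy.

## Retrosynthetic overview

1. Target ⇐ Swern oxidation of the 9α,11,12-triol ⇐ singlet-oxygen ene reaction on a Δ8 drimene carrying 11,12-bis(silyloxymethyl) groups (gives 9α-OH and Δ7 together).
2. 6α-O and 5α-H (trans-decalin) ⇐ hydroboration of Δ5 in a drima-5,8-diene-11,12-diester.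
3. Ring B ⇐ intermolecular Diels–Alder of a ring-A diene, (R)-2,4,4-trimethyl-3-vinylcyclohex-2-enyl acetate, with DMAD, anti to the C1 acetate (sets C10).
4. Diene ⇐ CBS reduction (sets C1) of the dienone made by Stork–Danheiser chemistry from 3-ethoxy-2-methylcyclohexenone.
5. Ring order: ring A is bought as a cyclohexenone; ring B is formed by the [4+2].

## Route

**Step 1**
Reactants: 1, 3-ethoxy-2-methylcyclohex-2-en-1-one; 2, iodomethane
Product: 3, 3-ethoxy-2,6,6-trimethylcyclohex-2-en-1-one
Conditions: LDA, THF, −78 °C, then MeI; second cycle in the same flask: LDA, −78 °C, then MeI, −78 → 0 °C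
Reagents that add atoms: iodomethane, CI (two CH3)
Why: Stork–Danheiser kinetic α′-enolate alkylation of a vinylogous ester, run twice, places the gem-dimethyl (future C4) next to the ketone; no stereocentre.

**Step 2**
Reactants: 3; 4, vinylmagnesium bromide
Product: 5, 2,4,4-trimethyl-3-vinylcyclohex-2-en-1-one
Conditions: CH2=CHMgBr, CeCl3, THF, −78 → 0 °C; then 1 M HCl, rt
Reagents that add atoms: vinylmagnesium bromide, C=C[Mg]Br; water, O (new carbonyl oxygen)
Why: 1,2-addition to the non-enolisable ketone, then acid hydrolysis with 1,3-carbonyl transposition (Stork–Danheiser), puts the vinyl group next to CMe2 and the ketone at the future C1.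

**Step 3**
Reactants: 5
Product: 6, (R)-2,4,4-trimethyl-3-vinylcyclohex-2-en-1-ol
Conditions: (S)-Me-CBS (20 mol %), catecholborane, toluene, −78 °C
Reagents that add atoms: none
Why: Corey–Bakshi–Shibata 1,2-reduction; the α-methyl alkenyl arm acts as the large group, so the (S)-catalyst gives the (R)-carbinol (future C1), and catecholborane spares the vinyl group.

**Step 4**
Reactants: 6; 7, acetic anhydride
Product: 8, (R)-2,4,4-trimethyl-3-vinylcyclohex-2-en-1-yl acetate
Conditions: Ac2O, Et3N, DMAP, CH2Cl2, 0 °C → rt
Reagents that add atoms: acetic anhydride, CC(=O)OC(C)=O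
Why: DMAP-catalysed acylation with no change at the stereocentre; capping the OH prevents H-bond-directed syn cycloaddition and oxa-Michael addition to DMAD.

**Step 5**
Reactants: 8; 9, dimethyl acetylenedicarboxylate (DMAD)
Product: 10, dimethyl 1β-acetoxy-drima-5,8-diene-11,12-dioate (1R,10S; 10β-CH3)
Conditions: DMAD (2 equiv), BHT (cat.), neat, 110 °C, sealed tube; chromatographic removal of the minor diastereomer
Reagents that add atoms: DMAD, COC(=O)C#CC(=O)OC
Why: Thermal Diels–Alder of the semicyclic diene forms ring B with C11 and C12; A(1,2) strain holds the C1 acetate pseudoaxial, so DMAD bonds to C10 on the opposite face and the C10 methyl ends cis to the acetate (1β-OAc, 10β-CH3).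

**Step 6**
Reactants: 10
Product: 11, dimethyl 1β-acetoxy-6α-hydroxy-5α-drim-8-ene-11,12-dioate
Conditions: BH3·THF (1.5 equiv), THF, 0 °C → rt; then 30 % H2O2, aq NaOAc, 0 °C → rt
Reagents that add atoms: hydrogen peroxide, OO (the 6-OH oxygen)
Why: Hydroboration–oxidation of the trisubstituted Δ5 olefin; syn addition from the α-face (β-face blocked by the axial 10β- and 4β-methyls) gives 5α-H and 6α-OH, while the tetrasubstituted diester olefin is too electron-poor to react.

**Step 7**
Reactants: 11
Product: 12, 5α-drim-8-ene-1β,6α,11,12-tetraol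
Conditions: DIBAL-H (10 equiv), CH2Cl2, −78 → 0 °C; Rochelle salt work-up
Reagents that add atoms: none
Why: Hydride reduction of both conjugated esters to the cis-ene-1,4-diol, with reductive loss of the C1 acetate; no stereocentre is touched.

**Step 8**
Reactants: 12; 13, tert-butyldimethylsilyl chloride
Product: 14, 11,12-bis(tert-butyldimethylsilyloxy)-5α-drim-8-ene-1β,6α-diol
Conditions: TBSCl (2.2 equiv), imidazole, DMF/CH2Cl2, −20 → 0 °C
Reagents that add atoms: TBSCl, CC(C)(C)[Si](C)(C)Cl
Why: Kinetic silylation takes the two primary allylic alcohols and leaves the hindered secondary 1β-OH (neopentyl-type) and 6α-OH free; basic conditions avoid dihydrofuran formation.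

**Step 9**
Reactants: 14; 7, acetic anhydride
Product: 15, 1β,6α-diacetoxy-11,12-bis(tert-butyldimethylsilyloxy)-5α-drim-8-ene
Conditions: Ac2O, DMAP, pyridine, rt
Reagents that add atoms: acetic anhydride, CC(=O)OC(C)=O
Why: DMAP-catalysed acetylation of both equatorial secondary alcohols with retention; TBS ethers are stable.

**Step 10**
Reactants: 15
Product: 16, 1β,6α-diacetoxy-11,12-bis(tert-butyldimethylsilyloxy)-5α-drim-7-en-9α-ol
Conditions: O2, TPP (cat.), visible light, CH2Cl2, 0 °C; then PPh3
Reagents that add atoms: oxygen (as singlet O2), O=O (one O retained)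
Why: Schenck ene reaction; 1O2 attacks the electron-rich tetrasubstituted Δ8 olefin from the α-face (β-face screened by 10β-CH3), bonds to C9 and abstracts the axial 7α-H (the C11/C12 hydrogens geminal to OSi are deactivated), giving the 9α-hydroperoxide with Δ7, which PPh3 reduces to 9α-OH.

**Step 11**
Reactants: 16
Product: 17, 1β,6α-diacetoxy-5α-drim-7-ene-9α,11,12-triol
Conditions: HF·pyridine, pyridine/THF, 0 °C → rt
Reagents that add atoms: none
Why: Buffered fluoride desilylation frees the two primary alcohols without acetate migration or ionisation of the tertiary allylic alcohol.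

**Step 12**
Reactants: 17
Product: 18, target
Conditions: (COCl)2, DMSO, CH2Cl2, −78 °C; Et3N, −78 → −20 °C
Reagents that add atoms: none
Why: Swern oxidation converts both primary alcohols (allylic C12, α-hydroxy C11) to aldehydes; the tertiary 9-OH and the acetates are inert, and C9 is quaternary so it cannot epimerise.

## Compound list

1 | 3-ethoxy-2-methylcyclohex-2-en-1-one | CCOC1=C(C)C(=O)CCC1 | starting material
2 | iodomethane | CI | starting material
3 | 3-ethoxy-2,6,6-trimethylcyclohex-2-en-1-one | CCOC1=C(C)C(=O)C(C)(C)CC1 | intermediate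
4 | vinylmagnesium bromide | C=C[Mg]Br | starting material
5 | 2,4,4-trimethyl-3-vinylcyclohex-2-en-1-one | C=CC1=C(C)C(=O)CCC1(C)C | intermediate
6 | (R)-2,4,4-trimethyl-3-vinylcyclohex-2-en-1-ol | C=CC1=C(C)[C@H](O)CCC1(C)C | intermediate
7 | acetic anhydride | CC(=O)OC(C)=O | starting material
8 | (R)-2,4,4-trimethyl-3-vinylcyclohex-2-en-1-yl acetate | C=CC1=C(C)[C@H](OC(C)=O)CCC1(C)C | intermediate
9 | dimethyl acetylenedicarboxylate | COC(=O)C#CC(=O)OC | starting material
10 | dimethyl 1β-acetoxy-drima-5,8-diene-11,12-dioate | COC(=O)C1=C(C(=O)OC)[C@@]2(C)[C@H](OC(C)=O)CCC(C)(C)C2=CC1 | intermediate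
11 | dimethyl 1β-acetoxy-6α-hydroxy-5α-drim-8-ene-11,12-dioate | O[C@H]1CC(C(=O)OC)=C(C(=O)OC)[C@@]2(C)[C@H](OC(C)=O)CCC(C)(C)[C@H]12 | intermediate
12 | 5α-drim-8-ene-1β,6α,11,12-tetraol | O[C@H]1CC(CO)=C(CO)[C@@]2(C)[C@H](O)CCC(C)(C)[C@H]12 | intermediate
13 | tert-butyldimethylsilyl chloride | CC(C)(C)[Si](C)(C)Cl | starting material
14 | 11,12-bis(TBS-oxy)-5α-drim-8-ene-1β,6α-diol | O[C@H]1CC(CO[Si](C)(C)C(C)(C)C)=C(CO[Si](C)(C)C(C)(C)C)[C@@]2(C)[C@H](O)CCC(C)(C)[C@H]12 | intermediate
15 | 1β,6α-diacetoxy-11,12-bis(TBS-oxy)-5α-drim-8-ene | CC(=O)O[C@H]1CC(CO[Si](C)(C)C(C)(C)C)=C(CO[Si](C)(C)C(C)(C)C)[C@@]2(C)[C@H](OC(C)=O)CCC(C)(C)[C@H]12 | intermediate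
16 | 1β,6α-diacetoxy-11,12-bis(TBS-oxy)-5α-drim-7-en-9α-ol | CC(=O)O[C@H]1C=C(CO[Si](C)(C)C(C)(C)C)[C@](O)(CO[Si](C)(C)C(C)(C)C)[C@@]2(C)[C@H](OC(C)=O)CCC(C)(C)[C@H]12 | intermediate
17 | 1β,6α-diacetoxy-5α-drim-7-ene-9α,11,12-triol | CC(=O)O[C@H]1C=C(CO)[C@](O)(CO)[C@@]2(C)[C@H](OC(C)=O)CCC(C)(C)[C@H]12 | intermediate
18 | 1β,6α-diacetoxy-9α-hydroxy-5α-drim-7-ene-11,12-dial | CC(=O)O[C@H]1C=C(C=O)[C@](O)(C=O)[C@@]2(C)[C@H](OC(C)=O)CCC(C)(C)[C@H]12 | target

## Totals and risks

Total steps: 12. Longest linear sequence: 12 (from compound 1).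

Three steps most likely to fail, each with an approach-changing fallback:

1. **Step 5 (Diels–Alder).** The congested tetrasubstituted diene may react slowly or with modest anti-facial selectivity. Fallback: tether the dienophile. Esterify the enantiomeric (S)-dienol (from (R)-CBS) with an acetylenedicarboxylic acid monoester and run an intramolecular Diels–Alder, which delivers C9 syn to the C1 oxygen and fixes C10 absolutely. After lactone reduction, correct C1 by oxidation and NaBH4 reduction (hydride anti to the 10-methyl gives 1β-OH).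

2. **Step 6 (hydroboration).** Addition to Δ5, flanked by two quaternary carbons, may be slow, and borane may attack the esters. Fallback: hydrogenate Δ5 from the α-face (gives 5α-H), then NBS γ-bromination and DBU elimination to the 6,8-diene. Reduce and silylate as in steps 7–8, then add 1O2 in a [4+2] from the α-face and reduce the endoperoxide. This gives the cis-6α,9α-diol with Δ7 in one operation and also replaces step 10.

3. **Step 10 (singlet-oxygen ene).** Regiochemistry may be imperfect (abstraction of C11/C12 hydrogens, or O at C8), and the 6-acetate may slow the reaction. Fallback: epoxidise Δ8 from the α-face with mCPBA and isomerise the 8α,9α-epoxide to the 9α-hydroxy-Δ7 allylic alcohol with an aluminium amide (Et2Al-TMP), which removes the 7α-H by syn-elimination.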